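The route rests on cutting the C9–C10 bond (chain numbered from the CH2OH carbon C1), the sp3–sp2 bond that links the C9 methylene to the E-trisubstituted C10=C11 alkene. The key step exploits that C9 is homoallylic to the C6=C7 alkene: C8–C9 is carried as the terminal vinyl group of a 1,3-diene. In one flask 9-BBN places boron on C9, hydroxide frees the C1 alcohol, and palladium joins C9 to C10 of an (E)-vinyl iodide that already holds the trimethylcyclohexanol ring with its free tertiary alcohol, so the natural product is formed directly. The precursor is a conjugated triene acetate made from geranyl acetate.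

Key step: step 6

Assumption: the cyclase is taken to fold (E)-geranylacetone as it folds the first ring of its natural substrate, which gives the (4aS,8aS) enol ether that maps onto the (1S,2S) ring of the target.

Step 1
Reactants: 1 (E)-geranylacetone
Product: 2 (4aS,8aS)-2,5,5,8a-tetramethyl-4a,5,6,7,8,8a-hexahydro-4H-chromene
Conditions: squalene–hopene cyclase from Alicyclobacillus acidocaldarius (recombinant E. coli whole cells), citrate buffer pH 6.0, 0.2 % Triton X-100, 30 °C; extraction with base-washed solvent
Reagents that add atoms: none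
Why: Enzymatic Brønsted-acid polyene cyclization, in which the cyclase protonates the terminal trisubstituted alkene of the chair-folded substrate, the central E alkene closes the six-membered ring by anti addition and the ketone oxygen traps the tertiary cation, so that both trans-fused centres (4aS,8aS) should be set by the enzyme pocket together with the E geometry of that alkene.

Step 2
Reactants: 2 (4aS,8aS)-2,5,5,8a-tetramethyl-4a,5,6,7,8,8a-hexahydro-4H-chromene
Product: 4 (1S,2S)-2-(but-3-yn-1-yl)-1,3,3-trimethylcyclohexan-1-ol, via but-2-ynyl alkoxide 3 (not isolated)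
Conditions: KH (4 equiv), H2N(CH2)3NH2/THF, 0 → 25 °C; then aq NH4Cl
Reagents that add atoms: none
Why: Base-induced eliminative ring scission of a cyclic enol ether (anti E2 of the vinylic hydrogen that lies trans to the ring oxygen, the reaction type by which amide bases open 2-alkyl-dihydrofurans and -dihydropyrans to alkynols) should expel the tertiary alkoxide and leave a but-2-ynyl chain, which the same potassium 3-aminopropylamide moves by one position to the terminal acetylide (alkyne zipper isomerization) without touching either stereocentre.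

Step 3
Reactants: 4 (1S,2S)-2-(but-3-yn-1-yl)-1,3,3-trimethylcyclohexan-1-ol
Product: 6 (1S,2S)-2-[(3E)-4-iodo-3-methylbut-3-en-1-yl]-1,3,3-trimethylcyclohexan-1-ol, via alkenylalane 5 (not isolated)
Conditions: Me3Al (3.5 equiv), Cp2ZrCl2 (0.3 equiv), CH2Cl2, 0 → 25 °C; then I2, THF, −30 → 0 °C; aq NaHCO3/Na2S2O3
Reagents that add atoms: trimethylaluminium C[Al](C)C; iodine [I][I]
Why: Negishi zirconium-catalysed carboalumination adds methyl and aluminium syn across the terminal alkyne (methyl to the inner carbon, aluminium to the terminal one) while the hydroxyl rides as its dimethylaluminium alkoxide, and iodinolysis with retention should give the (E)-iodide.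

Step 4
Reactants: 7 geranyl acetate
Product: 9 (2E,6E)-3,7-dimethyl-8-oxoocta-2,6-dien-1-yl acetate, via allylic alcohol 8 (not isolated)
Conditions: SeO2 (0.3 equiv), t-BuOOH (3 equiv), salicylic acid (0.1 equiv), CH2Cl2, 25 °C; aqueous wash; then MnO2, CH2Cl2, 25 °C
Reagents that add atoms: selenium dioxide O=[Se]=O (catalytic oxygen carrier); tert-butyl hydroperoxide CC(C)(C)OO
Why: SeO2 allylic oxidation (ene reaction followed by [2,3]-sigmatropic shift) is selective for the E methyl group of the electron-rich terminal alkene, the C2=C3 alkene being deactivated by its allylic acetate, and MnO2 should then oxidise the allylic alcohol in the crude mixture to the (E)-enal.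

Step 5
Reactants: 9 (2E,6E)-3,7-dimethyl-8-oxoocta-2,6-dien-1-yl acetate
Product: 10 (2E,6E)-3,7-dimethylnona-2,6,8-trien-1-yl acetate
Conditions: Ph3PCH3Br (1.15 equiv), KHMDS (1.1 equiv), THF, 0 °C; then 9, −78 → 0 °C
Reagents that add atoms: methyltriphenylphosphonium bromide C[P+](c1ccccc1)(c1ccccc1)c1ccccc1.[Br-]
Why: Wittig methylenation of the aldehyde by the non-stabilised ylide is far faster than attack on the acetate at low temperature and leaves the geometry of the C6=C7 alkene untouched.

Step 6
Reactants: 10 (2E,6E)-3,7-dimethylnona-2,6,8-trien-1-yl acetate; 6 (1S,2S)-2-[(3E)-4-iodo-3-methylbut-3-en-1-yl]-1,3,3-trimethylcyclohexan-1-ol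
Product: 13 preluffariellolide A, via acetoxy alkylborane 11 (not isolated), via hydroxy alkylborane 12 (not isolated)
Conditions: 10 (1.5 equiv), 9-BBN (1.55 equiv), THF, 0 → 40 °C; then 3 M aq NaOH, MeOH, 25 °C; then 6 (1.0 equiv), Pd(dppf)Cl2 (5 mol %), AsPh3 (5 mol %), THF/H2O, 50 °C
Reagents that add atoms: none
Why: Mechanism: 9-BBN adds anti-Markovnikov to the monosubstituted C8=C9 vinyl of the diene (boron on C9), hydroxide turns the borane into its hydroxyborate and cleaves the acetate, zerovalent palladium formed from Pd(dppf)Cl2 inserts into the C10–I bond of 6, the primary alkyl group moves from boron to palladium and reductive elimination forms C9–C10. The closest known reaction type is the B-alkyl Suzuki–Miyaura coupling of a 9-BBN adduct with an alkenyl iodide. No ring is closed and no stereocentre is created; the (1S,2S) ring centres of 6 are spectators. The step needs regioselective hydroboration, which the bulk of 9-BBN should secure by taking the only monosubstituted alkene and leaving the three trisubstituted ones, so that the diene is expected to stop at the homoallylic borane. It needs retention of the E geometry at C10=C11, which oxidative addition and reductive elimination at an sp2 carbon provide, and reductive elimination faster than β-hydride loss towards the diene, which the wide bite angle of dppf favours. The acetate is removed before palladium is added so that no allylpalladium species can form from the C1–C3 allylic ester.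

Compound list
1 | (E)-geranylacetone, (5E)-6,10-dimethylundeca-5,9-dien-2-one | CC(=O)CC/C=C(\C)CCC=C(C)C | starting material
2 | (4aS,8aS)-2,5,5,8a-tetramethyl-4a,5,6,7,8,8a-hexahydro-4H-chromene (trans-fused bicyclic enol ether) | CC1=CC[C@H]2C(C)(C)CCC[C@]2(C)O1 | intermediate
3 | (1S,2S)-2-(but-2-yn-1-yl)-1,3,3-trimethylcyclohexan-1-ol (formed as its potassium alkoxide) | CC#CC[C@H]1C(C)(C)CCC[C@]1(C)O | intermediate
4 | (1S,2S)-2-(but-3-yn-1-yl)-1,3,3-trimethylcyclohexan-1-ol | C#CCC[C@H]1C(C)(C)CCC[C@]1(C)O | intermediate
5 | dimethylaluminium alkoxide of (1S,2S)-2-[(3E)-4-(dimethylalumanyl)-3-methylbut-3-en-1-yl]-1,3,3-trimethylcyclohexan-1-ol | C[Al](C)/C=C(\C)CC[C@H]1C(C)(C)CCC[C@]1(C)O[Al](C)C | intermediate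
6 | (1S,2S)-2-[(3E)-4-iodo-3-methylbut-3-en-1-yl]-1,3,3-trimethylcyclohexan-1-ol | I/C=C(\C)CC[C@H]1C(C)(C)CCC[C@]1(C)O | intermediate
7 | geranyl acetate, (2E)-3,7-dimethylocta-2,6-dien-1-yl acetate | CC(=O)OC/C=C(\C)CCC=C(C)C | starting material
8 | (2E,6E)-8-hydroxy-3,7-dimethylocta-2,6-dien-1-yl acetate | CC(=O)OC/C=C(\C)CC/C=C(\C)CO | intermediate
9 | (2E,6E)-3,7-dimethyl-8-oxoocta-2,6-dien-1-yl acetate | CC(=O)OC/C=C(\C)CC/C=C(\C)C=O | intermediate
10 | (2E,6E)-3,7-dimethylnona-2,6,8-trien-1-yl acetate | CC(=O)OC/C=C(\C)CC/C=C(\C)C=C | intermediate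
11 | 9-[(3E,7E)-9-acetoxy-3,7-dimethylnona-3,7-dien-1-yl]-9-borabicyclo[3.3.1]nonane | CC(=O)OC/C=C(\C)CC/C=C(\C)CCB1C2CCCC1CCC2 | intermediate
12 | 9-[(3E,7E)-9-hydroxy-3,7-dimethylnona-3,7-dien-1-yl]-9-borabicyclo[3.3.1]nonane (present as its sodium hydroxyborate) | OC/C=C(\C)CC/C=C(\C)CCB1C2CCCC1CCC2 | intermediate
13 | preluffariellolide A, (1S,2S)-2-[(3E,7E,11E)-13-hydroxy-3,7,11-trimethyltrideca-3,7,11-trien-1-yl]-1,3,3-trimethylcyclohexan-1-ol | C/C(=C\CO)CC/C=C(\C)CC/C=C(\C)CC[C@H]1C(C)(C)CCC[C@]1(C)O | target

Total step count: 6. Longest linear sequence: 4 steps (steps 1, 2, 3 and 6); the second branch is steps 4, 5 and 6.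

Steps most likely to fail

Step 2. The anti-elimination of the hindered tertiary alkoxide may be slow, and the triple bond may wander towards the ring, which would erode the configuration at the ring CH. The fallback sets out from 2 and avoids any base-driven scission. Dilute aqueous HCl in THF opens the enol ether to 4-[(1S,2S)-2-hydroxy-2,6,6-trimethylcyclohexyl]butan-2-one F1. TESOTf/2,6-lutidine gives the silyl ether 4-[(1S,2S)-2,6,6-trimethyl-2-(triethylsilyloxy)cyclohexyl]butan-2-one F2. Kinetic deprotonation of the methyl group with LDA and trapping with ClP(O)(OEt)2 gives the enol phosphate diethyl 4-[(1S,2S)-2,6,6-trimethyl-2-(triethylsilyloxy)cyclohexyl]but-1-en-2-yl phosphate F3. A second charge of LDA eliminates it to the protected alkyne triethyl{[(1S,2S)-2-(but-3-yn-1-yl)-1,3,3-trimethylcyclohexyl]oxy}silane F4, and Bu4NF returns to the route at 4.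

Step 1. The non-natural ketone may be turned over slowly in the enzyme pocket, or the cation may be lost by deprotonation or hydration before the oxygen closes the second ring. The fallback sets out from 1 and replaces the enzyme by a chemical chiral proton source. The SnCl4 complex of an enantiopure BINOL monoalkyl ether (a Lewis-acid-assisted chiral Brønsted acid, in the antipode that leads to the (4aS,8aS) series) in toluene at −78 °C should effect the same protonative cyclization with ketone-oxygen capture. It returns to the route at 2 and makes no compound outside the list (F0).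

Step 6. Hydroboration of the conjugated diene may be sluggish, and transmetallation of the homoallylic borate may be slow enough for protodeboronation or β-hydride loss to compete. The fallback sets out from 10 through the same borane 11 and changes the coupling to an alkylzinc–alkenyl iodide union. Oxidation with NaBO3·4H2O gives (2E,6E)-9-hydroxy-3,7-dimethylnona-2,6-dien-1-yl acetate F5. I2/PPh3/imidazole converts it into (2E,6E)-9-iodo-3,7-dimethylnona-2,6-dien-1-yl acetate F6. Zinc dust with LiCl in THF inserts to give [(3E,7E)-9-acetoxy-3,7-dimethylnona-3,7-dien-1-yl]zinc iodide F7. Negishi coupling of F7 (in excess, to cover the free hydroxyl) with 6 under Pd(PPh3)4 at 25 °C, where the alkenyl iodide should react far faster than the allylic acetate, gives preluffariellolide A acetate F8. K2CO3 in MeOH returns to the route at 13.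

Further compounds
F0 | step 1 | none | none
F1 | step 2 | 4-[(1S,2S)-2-hydroxy-2,6,6-trimethylcyclohexyl]butan-2-one | CC(=O)CC[C@H]1C(C)(C)CCC[C@]1(C)O
F2 | step 2 | 4-[(1S,2S)-2,6,6-trimethyl-2-(triethylsilyloxy)cyclohexyl]butan-2-one | CC(=O)CC[C@H]1C(C)(C)CCC[C@]1(C)O[Si](CC)(CC)CC
F3 | step 2 | diethyl 4-[(1S,2S)-2,6,6-trimethyl-2-(triethylsilyloxy)cyclohexyl]but-1-en-2-yl phosphate | C=C(CC[C@H]1C(C)(C)CCC[C@]1(C)O[Si](CC)(CC)CC)OP(=O)(OCC)OCC
F4 | step 2 | triethyl{[(1S,2S)-2-(but-3-yn-1-yl)-1,3,3-trimethylcyclohexyl]oxy}silane | C#CCC[C@H]1C(C)(C)CCC[C@]1(C)O[Si](CC)(CC)CC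
F5 | step 6 | (2E,6E)-9-hydroxy-3,7-dimethylnona-2,6-dien-1-yl acetate | CC(=O)OC/C=C(\C)CC/C=C(\C)CCO
F6 | step 6 | (2E,6E)-9-iodo-3,7-dimethylnona-2,6-dien-1-yl acetate | CC(=O)OC/C=C(\C)CC/C=C(\C)CCI
F7 | step 6 | [(3E,7E)-9-acetoxy-3,7-dimethylnona-3,7-dien-1-yl]zinc iodide | CC(=O)OC/C=C(\C)CC/C=C(\C)CC[Zn]I
F8 | step 6 | preluffariellolide A acetate | CC(=O)OC/C=C(\C)CC/C=C(\C)CC/C=C(\C)CC[C@H]1C(C)(C)CCC[C@]1(C)O
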